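Divide a run's last target reading by the equivalents of reagent charged, and read its temperature afterwards.

| setting | blue | amber | ochre | epsilon | delta | gamma |
|---|---|---|---|---|---|---|
| substrate | 13 mM | 30 mM | 20 mM | 20 mM | 20 mM | 20 mM |
| reagent | 0.60 equiv | 0.60 equiv | 0.90 equiv | 0.600 equiv | 0.600 equiv | 0.600 equiv |
| temperature | −5 °C | 15 °C | −5 °C |  | 0 °C | 30 °C |
| remark | run made earlier | run made earlier | run made earlier | at 0 °C until 6.0 min, from then on at 30 °C |  |  |
| time |  |  |  | 12 min | 12 min | 12 min |

- blue (time / min: target / %): 3.00: 24.8; 6.00: 36.6; 8.00: 40.0; 12.0: 44.4; 15.0: 46.6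
- amber (time / min: target / %): 0.500: 22.7; 1.00: 31.1; 2.00: 38.3; 4.00: 42.8; 8.00: 44.8
- ochre (time / min: target / %): 1.00: 15.4; 2.00: 29.1; 4.00: 43.8; 8.00: 56.4; 15.0: 63.6

(scatter of a reading: 0.3 percentage points)

- what was read earlier has a scatter of 0.3 percentage points, one standard deviation
- a reading or a percentage of target counts all its forms, free or not

- the flask with the highest amount of target, in percent of the substrate charged ("all alike" if they lie within 1.5 percentage points) (epsilon / delta / gamma / all alike)
- final target, as a percentage of the substrate charged, in epsilon
- final target, as a percentage of the substrate charged, in delta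
- final target, as a percentage of the substrate charged, in gamma

I compared blue with amber, the simulated run charged with the same equivalents. Both held 0.60 equiv, but amber stood at 15 °C against −5 °C, with [substrate] of 30 mM against 13 mM. Amber passed half of its last reading by 0.500 min, blue half by 3.00 min, a reading time 6.00 times shorter. Yet their last readings lay 1.8 percentage points apart. Ochre, at blue's temperature with 0.90 equiv and 20 mM, reached 63.6%, more than blue, but its last two readings still lay 7.2 points apart, so I kept it out of the mean. So I treated reagent as the limiting reagent and carried the yield per equivalent, the target made in percent of substrate charged per equivalent of reagent charged: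

blue 0.777, amber 0.747, mean 0.762

target at 0.600 equiv: 0.762 × 0.600 equiv = 45.7%

I then asked whether the clock or the charge would hold the answer at the time given. Blue at 12.0 min already held nearly all of its last reading, and delta is warmer and richer. Gamma is warmer still, and epsilon is delta until 6.0 min, then gamma's temperature. I therefore committed to 45.7% in each flask and to all alike. The call was narrow: blue and amber differed by 1.8 points, against a margin of 1.5 points.

The forecast, holding that in gamma “the loss is nearly equal to product formation”, gave 46.5% for epsilon, 47.5% for delta and 35% for gamma, with delta highest.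

The flasks gave 47.8% in epsilon, 47.2% in delta and 48.3% in gamma: all alike.

    substrate + reagent ⇌ intermediate (K = 51.0 /M, k = 1.40 /M/s, Ea = 37.0 kJ/mol, ΔH = −23.0 kJ/mol)
    released group → by-product carried off (k = 0.200 /s, Ea = 69.0 kJ/mol)
    crystals ⇌ target, rate k3*(cs3 - [target]) while solid is left; crystals form when [target] > cs3 (solubility = 13.0 mM, k = 0.220 /s)
    intermediate ⇌ target + released group (K = 0.00340 M, k = 0.0270 /s, Ea = 65.0 kJ/mol, ΔH = −71.0 kJ/mol)
    substrate + intermediate → side product (k = 0.470 /M/s, Ea = 36.0 kJ/mol)
    (constants at 0 °C)

Read back, delta gave 0.787 per equivalent and gamma 0.805, so my 45.7% lay 1.5 points below delta and 2.6 points below gamma. At 12.0 min, delta held 2.69% of its reagent and gamma 0.300%. Delta's neighbour differs in one setting, 0.240 equiv of reagent in place of 0.600 equiv, and the same multiplication gives 0.762 × 0.240 equiv = 18.3%. At 12.0 min that neighbour held 0.114% of its reagent and 70.4% of the substrate, and its target stood at 18.4%.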